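**Plan**
- Locants: the ring is O1–O2–C3–C4–C5. C3 carries CH3 and CH2CO2H. C5 carries CH3 and the chain C1'–C16'.
- Cuts, in retrosynthetic order: C9'=C10' (Horner–Wadsworth–Emmons), C2'–C3' (cross-metathesis, then diimide), C5–C1' (allylation of a C5 peroxycarbenium ion), both ring C–O bonds (dioxygen out, C3–C5 bond closed, giving a cyclopropanol), and C4 (CH2 from CH2I2 onto a silyl enol ether).
- Enabling feature: C3 and C5 are both fully substituted and are spanned by the single methylene C4. C3–C4–C5 therefore maps onto a cyclopropane and O1–O2 onto dioxygen. A hydroxyl on C5 (ketone level, later replaced by the chain) triggers scission of C3–C5 toward a tertiary C3 radical.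
- Forward order: keto ester, silyl enol ether, siloxycyclopropane, aerobic ring expansion from the three- to the five-membered ring, C5 acetate, allyl group, chain growth, and the triene last, because it would not survive dioxygen, Lewis acid or diimide.
- Stereochemistry: C3 forms racemic in the ring expansion. C5 is set relative to C3 by attack anti to the ester-bridged cation. The absolute configuration comes from separating the (R)-pantolactone esters. Two E alkenes come from the dienal and the third from the olefination.

Key step: step 3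

Assumption: compounds 1, 11, 13 and 17 are taken as commercial. Which ester from step 7 is the (3R,5S) isomer is to be settled by X-ray analysis or by the sign of rotation of the final acid.

Step 1
Reactants: 1 methyl 3-methyl-4-oxopentanoate (racemic)
Product: 2 methyl 3-methyl-4-(trimethylsilyloxy)pent-3-enoate (E/Z mixture)
Conditions: TMSCl, NaI, Et3N, MeCN, rt
Reagents that add atoms: chlorotrimethylsilane C[Si](C)(C)Cl
Why: Soft enolisation with Me3SiI made in situ equilibrates the silyl enol ethers, so the tetrasubstituted (thermodynamic) isomer should prevail, and its geometry is irrelevant because both cyclopropane stereocentres derived from it are erased in step 3.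

Step 2
Reactants: 2 methyl 3-methyl-4-(trimethylsilyloxy)pent-3-enoate
Product: 3 methyl 2-[1,2-dimethyl-2-(trimethylsilyloxy)cyclopropyl]acetate (racemic cis/trans mixture)
Conditions: Et2Zn, CH2I2, CH2Cl2, 0 °C to rt
Reagents that add atoms: diiodomethane ICI
Why: Furukawa-modified Simmons–Smith cyclopropanation, in which the electron-rich enol ether is the only alkene and takes up CH2 (the future C4); the two new stereocentres need no control.

Step 3
Reactants: 3 methyl 2-[1,2-dimethyl-2-(trimethylsilyloxy)cyclopropyl]acetate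
Product: 6 methyl 2-(5-hydroxy-3,5-dimethyl-1,2-dioxolan-3-yl)acetate (racemic; both C5 epimers), via cyclopropanol 4 (not isolated), via hydroperoxy ketone 5 (not isolated)
Conditions: citric acid (cat.), MeOH, 0 °C; then Mn(acac)2 (2 mol %), O2 (1 atm), toluene, rt
Reagents that add atoms: dioxygen O=O
Why: Methanolysis frees cyclopropanol 4, whose manganese alkoxide is oxidised by dioxygen to a cyclopropyloxy radical; β-scission of the C5–C3 bond gives the tertiary β-keto alkyl radical at C3, triplet dioxygen adds to it, and the peroxyl radical is reduced to hydroperoxide 5 by hydrogen transfer within the manganese cycle. Hydroperoxide 5 then adds to its own ketone in a 5-exo-trig closure to give the peroxy hemiketal, so that O1–O2 stands where the C3–C5 bond of the three-membered ring stood (ring expansion by two atoms). The closest known reaction type is the aerobic oxidation of cyclopropanols to 1,2-dioxolan-3-ols catalysed by Mn(acac)2 or Co(acac)2. C3 forms from a planar radical and is therefore racemic (resolved in step 7), while the C5 hemiketal centre is labile and is erased in step 5. The step needs scission of C5–C3 rather than C5–C4, which the two alkyl groups on C3 secure (tertiary against primary radical), and it needs the ester to stay untouched, which neutral conditions and immediate oxidation of 4 should secure.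

Step 4
Reactants: 6 methyl 2-(5-hydroxy-3,5-dimethyl-1,2-dioxolan-3-yl)acetate
Product: 7 methyl 2-(5-acetoxy-3,5-dimethyl-1,2-dioxolan-3-yl)acetate (racemic; both C5 epimers)
Conditions: Ac2O, pyridine, DMAP (cat.), CH2Cl2, 0 °C
Reagents that add atoms: acetic anhydride CC(=O)OC(C)=O
Why: Acylation of the peroxy hemiketal hydroxyl installs a leaving group that ionises under mild Lewis acid, and the C5 epimers converge on one cation.

Step 5
Reactants: 7 methyl 2-(5-acetoxy-3,5-dimethyl-1,2-dioxolan-3-yl)acetate
Product: 9 methyl rac-2-[(3R*,5S*)-3,5-dimethyl-5-(prop-2-en-1-yl)-1,2-dioxolan-3-yl]acetate, via bridged dioxanylium triflate 8 (not isolated)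
Conditions: allylSiMe3, TMSOTf (cat.), CH2Cl2, −78 °C
Reagents that add atoms: allyltrimethylsilane C=CC[Si](C)(C)C
Why: Hosomi–Sakurai allylation of a peroxycarbenium ion, in which the ester carbonyl of the larger C3 arm bridges the C5 cation from its own face (ion 8), so the allylsilane should enter anti and place the allyl group trans to CH2CO2Me, which sets C5 relative to C3.

Step 6
Reactants: 9 methyl rac-2-[(3R*,5S*)-3,5-dimethyl-5-(prop-2-en-1-yl)-1,2-dioxolan-3-yl]acetate
Product: 10 rac-2-[(3R*,5S*)-3,5-dimethyl-5-(prop-2-en-1-yl)-1,2-dioxolan-3-yl]acetic acid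
Conditions: LiOH, THF/H2O, 0 °C; then 1 M HCl
Reagents that add atoms: lithium hydroxide [Li+].[OH-]
Why: Saponification of an unhindered methyl ester, to which the tetrasubstituted dialkyl peroxide and both quaternary centres are inert.

Step 7
Reactants: 10 rac-2-[(3R*,5S*)-3,5-dimethyl-5-(prop-2-en-1-yl)-1,2-dioxolan-3-yl]acetic acid; 11 (R)-pantolactone
Product: 12 (3R)-4,4-dimethyl-2-oxooxolan-3-yl 2-[(3R,5S)-3,5-dimethyl-5-(prop-2-en-1-yl)-1,2-dioxolan-3-yl]acetate
Conditions: DCC, DMAP (cat.), CH2Cl2, 0 °C to rt; chromatographic separation of the two diastereomers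
Reagents that add atoms: none
Why: Steglich esterification with an enantiopure alcohol turns the racemate into two diastereomers, and their separation (resolution) delivers the (3R,5S) series, so the absolute configuration of C3 and C5 stems from (R)-pantolactone.

Step 8
Reactants: 12 pantolactone ester of the (3R,5S)-allyl dioxolane acid; 13 oct-7-en-1-ol
Product: 14 (3R)-4,4-dimethyl-2-oxooxolan-3-yl 2-[(3R,5S)-5-[(2E)-9-hydroxynon-2-en-1-yl]-3,5-dimethyl-1,2-dioxolan-3-yl]acetate (E major)
Conditions: second-generation Grubbs catalyst (5 mol %), 13 (3 equiv), CH2Cl2, 40 °C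
Reagents that add atoms: none
Why: Olefin cross-metathesis of two terminal alkenes driven by loss of ethene; the alkene geometry is irrelevant, and hindered dialkyl peroxides tolerate ruthenium alkylidenes.

Step 9
Reactants: 14 (2E)-9-hydroxynon-2-enyl dioxolane ester
Product: 15 (3R)-4,4-dimethyl-2-oxooxolan-3-yl 2-[(3R,5S)-5-(9-hydroxynonyl)-3,5-dimethyl-1,2-dioxolan-3-yl]acetate
Conditions: 2-nitrobenzenesulfonylhydrazide, Et3N, CH2Cl2, rt
Reagents that add atoms: none
Why: Diimide reduction delivers H2 to the C=C bond in a concerted syn transfer and, unlike catalytic hydrogenation, leaves the O–O bond untouched.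

Step 10
Reactants: 15 9-hydroxynonyl dioxolane ester
Product: 16 (3R)-4,4-dimethyl-2-oxooxolan-3-yl 2-[(3R,5S)-3,5-dimethyl-5-(9-oxononyl)-1,2-dioxolan-3-yl]acetate
Conditions: TEMPO (cat.), PhI(OAc)2, CH2Cl2, rt
Reagents that add atoms: none
Why: Oxoammonium (TEMPO) oxidation of a primary alcohol stops at the aldehyde and is mild enough for ester, lactone and peroxide.

Step 11
Reactants: 17 (2E,4E)-hepta-2,4-dienal
Product: 18 (2E,4E)-hepta-2,4-dien-1-ol
Conditions: NaBH4, MeOH, 0 °C
Reagents that add atoms: none
Why: Borohydride 1,2-reduction of the aldehyde keeps both E double bonds.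

Step 12
Reactants: 18 (2E,4E)-hepta-2,4-dien-1-ol
Product: 19 (2E,4E)-1-bromohepta-2,4-diene
Conditions: PBr3, Et2O, −10 °C
Reagents that add atoms: phosphorus tribromide BrP(Br)Br
Why: SN2 bromination of a primary allylic alcohol through its phosphite ester, which at low temperature should keep position and geometry of the diene.

Step 13
Reactants: 19 (2E,4E)-1-bromohepta-2,4-diene
Product: 20 diethyl [(2E,4E)-hepta-2,4-dien-1-yl]phosphonate
Conditions: P(OEt)3, neat, 120 °C
Reagents that add atoms: triethyl phosphite CCOP(OCC)OCC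
Why: Michaelis–Arbuzov reaction of a reactive primary allylic bromide.

Step 14
Reactants: 16 9-oxononyl dioxolane ester; 20 diethyl [(2E,4E)-hepta-2,4-dien-1-yl]phosphonate
Product: 22 (3R)-4,4-dimethyl-2-oxooxolan-3-yl 2-[(3R,5S)-5-[(9E,11E,13E)-hexadeca-9,11,13-trien-1-yl]-3,5-dimethyl-1,2-dioxolan-3-yl]acetate, via lithiated phosphonate 21 (not isolated)
Conditions: LiN(SiMe3)2, THF, −78 °C; then 16, −78 °C to 0 °C
Reagents that add atoms: none
Why: Horner–Wadsworth–Emmons olefination with a preformed allylic phosphonate anion should give the new C9'=C10' bond mainly E, and since the aldehyde is the most electrophilic site and no free amide base is left, the β-peroxy ester should not be enolised.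

Step 15
Reactants: 22 pantolactone ester of the target acid
Product: 23 2-[(3R,5S)-5-[(9E,11E,13E)-hexadeca-9,11,13-trien-1-yl]-3,5-dimethyl-1,2-dioxolan-3-yl]acetic acid (target)
Conditions: LiOH, THF/H2O, 0 °C; then 1 M HCl to pH 3
Reagents that add atoms: lithium hydroxide [Li+].[OH-]
Why: Saponification of the activated α-acyloxy lactone ester frees the acid and the auxiliary without touching the peroxide, the triene or the quaternary stereocentres.

**Compound list**
1 | methyl 3-methyl-4-oxopentanoate (racemic) | CC(=O)C(C)CC(=O)OC | starting material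
2 | methyl 3-methyl-4-(trimethylsilyloxy)pent-3-enoate (E/Z mixture) | CC(O[Si](C)(C)C)=C(C)CC(=O)OC | intermediate
3 | methyl 2-[1,2-dimethyl-2-(trimethylsilyloxy)cyclopropyl]acetate (racemic cis/trans mixture) | COC(=O)CC1(C)CC1(C)O[Si](C)(C)C | intermediate
4 | methyl 2-(2-hydroxy-1,2-dimethylcyclopropyl)acetate (racemic cis/trans mixture, not isolated) | COC(=O)CC1(C)CC1(C)O | intermediate
5 | methyl 3-hydroperoxy-3-methyl-5-oxohexanoate (racemic, not isolated) | COC(=O)CC(C)(OO)CC(C)=O | intermediate
6 | methyl 2-(5-hydroxy-3,5-dimethyl-1,2-dioxolan-3-yl)acetate (racemic, both C5 epimers) | COC(=O)CC1(C)CC(C)(O)OO1 | intermediate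
7 | methyl 2-(5-acetoxy-3,5-dimethyl-1,2-dioxolan-3-yl)acetate (racemic, both C5 epimers) | COC(=O)CC1(C)CC(C)(OC(C)=O)OO1 | intermediate
8 | 3-methoxy-1,5-dimethyl-2,6,7-trioxabicyclo[3.2.1]oct-2-en-2-ium triflate (racemic, bridge forces the cis fusion, not isolated) | COC1=[O+]C2(C)CC(C)(C1)OO2.[O-]S(=O)(=O)C(F)(F)F | intermediate
9 | methyl rac-2-[(3R*,5S*)-3,5-dimethyl-5-(prop-2-en-1-yl)-1,2-dioxolan-3-yl]acetate (racemate, one enantiomer drawn) | C=CC[C@@]1(C)C[C@](C)(CC(=O)OC)OO1 | intermediate
10 | rac-2-[(3R*,5S*)-3,5-dimethyl-5-(prop-2-en-1-yl)-1,2-dioxolan-3-yl]acetic acid (racemate, one enantiomer drawn) | C=CC[C@@]1(C)C[C@](C)(CC(=O)O)OO1 | intermediate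
11 | (R)-pantolactone | CC1(C)COC(=O)[C@@H]1O | starting material
12 | (3R)-4,4-dimethyl-2-oxooxolan-3-yl 2-[(3R,5S)-3,5-dimethyl-5-(prop-2-en-1-yl)-1,2-dioxolan-3-yl]acetate | C=CC[C@@]1(C)C[C@](C)(CC(=O)O[C@H]2C(=O)OCC2(C)C)OO1 | intermediate
13 | oct-7-en-1-ol | OCCCCCCC=C | starting material
14 | (3R)-4,4-dimethyl-2-oxooxolan-3-yl 2-[(3R,5S)-5-[(2E)-9-hydroxynon-2-en-1-yl]-3,5-dimethyl-1,2-dioxolan-3-yl]acetate | OCCCCCC/C=C/C[C@@]1(C)C[C@](C)(CC(=O)O[C@H]2C(=O)OCC2(C)C)OO1 | intermediate
15 | (3R)-4,4-dimethyl-2-oxooxolan-3-yl 2-[(3R,5S)-5-(9-hydroxynonyl)-3,5-dimethyl-1,2-dioxolan-3-yl]acetate | OCCCCCCCCC[C@@]1(C)C[C@](C)(CC(=O)O[C@H]2C(=O)OCC2(C)C)OO1 | intermediate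
16 | (3R)-4,4-dimethyl-2-oxooxolan-3-yl 2-[(3R,5S)-3,5-dimethyl-5-(9-oxononyl)-1,2-dioxolan-3-yl]acetate | O=CCCCCCCCC[C@@]1(C)C[C@](C)(CC(=O)O[C@H]2C(=O)OCC2(C)C)OO1 | intermediate
17 | (2E,4E)-hepta-2,4-dienal | CC/C=C/C=C/C=O | starting material
18 | (2E,4E)-hepta-2,4-dien-1-ol | CC/C=C/C=C/CO | intermediate
19 | (2E,4E)-1-bromohepta-2,4-diene | CC/C=C/C=C/CBr | intermediate
20 | diethyl [(2E,4E)-hepta-2,4-dien-1-yl]phosphonate | CC/C=C/C=C/CP(=O)(OCC)OCC | intermediate
21 | lithium salt of the α-carbanion of 20 (not isolated) | [Li+].CC/C=C/C=C/[CH-]P(=O)(OCC)OCC | intermediate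
22 | (3R)-4,4-dimethyl-2-oxooxolan-3-yl 2-[(3R,5S)-5-[(9E,11E,13E)-hexadeca-9,11,13-trien-1-yl]-3,5-dimethyl-1,2-dioxolan-3-yl]acetate | CC/C=C/C=C/C=C/CCCCCCCC[C@@]1(C)C[C@](C)(CC(=O)O[C@H]2C(=O)OCC2(C)C)OO1 | intermediate
23 | 2-[(3R,5S)-5-[(9E,11E,13E)-hexadeca-9,11,13-trien-1-yl]-3,5-dimethyl-1,2-dioxolan-3-yl]acetic acid | CC/C=C/C=C/C=C/CCCCCCCC[C@@]1(C)C[C@](C)(CC(=O)O)OO1 | target

Total step count: 15. Longest linear sequence: 12 (steps 1–10, 14, 15).

**Steps most likely to fail**

1. Step 5. The open peroxycarbenium ion may be captured faster than the ester bridges it, which would erode the facial selectivity at C5. The Lewis acid may also start heterolysis of the O–O bond.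
   Fallback, from 6 back to 10 (replaces steps 4 to 6): compound 6 is lactonised under acid catalysis (camphorsulfonic acid, 5 Å molecular sieves, toluene, 40 °C). This gives the bridged peroxy ketal lactone 1,5-dimethyl-2,6,7-trioxabicyclo[3.2.1]octan-3-one F1. In F1 the leaving group on C5 is the carboxylate of the arm itself and is held covalently on the arm face. Opening with allyltrimethylsilane and TMSOTf in CH2Cl2 at −78 °C can then bring the nucleophile in only from the opposite face. It should give the silyl ester trimethylsilyl 2-[(3R*,5S*)-3,5-dimethyl-5-(prop-2-en-1-yl)-1,2-dioxolan-3-yl]acetate F2, which aqueous work-up turns into acid 10.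

2. Step 7. The two diastereomeric esters differ only at centres several bonds from the auxiliary, so chromatographic resolution may be incomplete.
   Fallback, from 10 back to 12: the racemic acid is resolved by crystallisation instead of chromatography. With 1-phenylethylamine (of the handedness that crystallises with the (3R,5S) acid) in ethyl acetate/hexane it forms two diastereomeric salts. The salt 1-phenylethylammonium 2-[(3R,5S)-3,5-dimethyl-5-(prop-2-en-1-yl)-1,2-dioxolan-3-yl]acetate F3 is recrystallised to constant rotation. Dilute HCl frees the enantiopure acid 2-[(3R,5S)-3,5-dimethyl-5-(prop-2-en-1-yl)-1,2-dioxolan-3-yl]acetic acid F4. This is esterified with 11 (DCC, DMAP) to give 12, where the pantolactone now serves only as protecting group.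

3. Step 3. The free cyclopropanol may be lost before oxidation, by lactonisation of its cis isomer onto the ester or by protolytic ring opening to the ketone. The manganese catalyst may also reduce the hydroperoxide further.
   Fallback, from 3 back to 6: an ionic two-stage route replaces radical capture of dioxygen. FeCl3 in DMF at 0 °C opens the siloxycyclopropane at the same C3–C5 bond and gives the tertiary chloride methyl 3-chloro-3-methyl-5-oxohexanoate F5. AgO2CCF3 with anhydrous H2O2 in Et2O at 0 °C (silver-assisted perhydrolysis of a tertiary halide) replaces chloride by OOH to give 5, which closes to 6.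

Further compounds
F1 | step 5 | rac-1,5-dimethyl-2,6,7-trioxabicyclo[3.2.1]octan-3-one | CC12CC(C)(CC(=O)O1)OO2
F2 | step 5 | trimethylsilyl rac-2-[(3R*,5S*)-3,5-dimethyl-5-(prop-2-en-1-yl)-1,2-dioxolan-3-yl]acetate | C=CC[C@@]1(C)C[C@](C)(CC(=O)O[Si](C)(C)C)OO1
F3 | step 7 | 1-phenylethylammonium 2-[(3R,5S)-3,5-dimethyl-5-(prop-2-en-1-yl)-1,2-dioxolan-3-yl]acetate (single enantiomer of the amine, its stereocentre left unspecified in the SMILES) | C=CC[C@@]1(C)C[C@](C)(CC(=O)[O-])OO1.CC([NH3+])c1ccccc1
F4 | step 7 | 2-[(3R,5S)-3,5-dimethyl-5-(prop-2-en-1-yl)-1,2-dioxolan-3-yl]acetic acid (single enantiomer) | C=CC[C@@]1(C)C[C@](C)(CC(=O)O)OO1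
F5 | step 3 | methyl 3-chloro-3-methyl-5-oxohexanoate (racemic) | COC(=O)CC(C)(Cl)CC(C)=O
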